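In a one-step world second substrate turns into target and the share of target stands at 100%. This flask has forks: a molecule of second substrate may decompose, may form target on loaded enzyme, or may meet target and free enzyme and give over-reaction product.

the same everywhere: starting material 0.20 M; free enzyme 0.0013 mol%

|  | second substrate | remark | time |
|---|---|---|---|
| larch | 0.10 equiv | run made earlier |  |
| ash | 0.73 equiv | run made earlier |  |
| autumn | 0.0800 equiv |  | 2.5 d |
| summer | 0.200 equiv |  | 2.5 d |
| dawn | 0.600 equiv |  | 2.5 d |
| spring | 2.00 equiv |  | 2.5 d |
| midnight | 6.00 equiv |  | 2.5 d |

- larch (time / d: target / %, over-reaction product / %): 0.500: 1.2, 0; 1.04: 1.5, 0; 1.67: 1.4, 0.1; 2.08: 1.8, 0.3; 2.50: 1.1, 0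
- ash (time / d: target / %, over-reaction product / %): 0.208: 5.4, 0.5; 0.417: 6.8, 0; 0.625: 6.7, 0; 1.25: 6.5, 0.4; 2.50: 6.5, 0.3

(readings scatter by 0.3 percentage points)

- steps thought possible: first complex <-> loaded enzyme + first product; starting material + free enzyme <-> first complex; second complex -> free enzyme + target; second substrate + free enzyme + target -> free enzyme + over-reaction product; second substrate -> decomposed reagent; second substrate + loaded enzyme <-> second complex
- "hardly changes" means that all values lie within two and a half points (for a concentration: within two and a half percent of the largest)

- share of target in all that became target or over-reaction product for autumn, summer, dawn, spring, midnight, in this order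
- the course of these numbers from the first flask to the last (rises, then falls / rises all the way / falls all the way / falls, then rises / hardly changes)

I follow one molecule of second substrate to the fork between target and over-reaction product. Its odds for over-reaction go as [target]·[free enzyme]/[loaded enzyme]. The step that gives target also releases free enzyme. As a working assumption I let [free enzyme]/[loaded enzyme] grow with [target], and the finished ratio of over-reaction product to target then goes as the square of the target made.

Two amounts remain: the target made, and the equal-share target, the target at which this rule puts over-reaction product level with target. The ash run supplies it. Its over-reaction readings average 0.240% against 6.5% target, a ratio of 3.69%, and this is rough, since each reading scatters by 0.3 percentage points. That gives an equal-share target of 33.8%.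

The larch run reads 1.4% target, less than ash, so target grows with charge and I expect the share to fall as the charge rises. For dawn, charged a little below ash, I expect about 96.4% or somewhat above.

The forecast gave 99.6%, 99%, 97%, 91% and 77%, a course that falls all the way, holding that the ratio of over-reaction product to target should “scale roughly with the reagent charge”, where I use the square of the target.

The flasks give 100%, 99.9%, 99.2%, 94.6% and 80.1%: the share falls all the way.

    first complex ⇌ loaded enzyme + first product (K = 6.00 M, k = 140 /min)
    starting material + free enzyme ⇌ first complex (K = 6.20 /M, k = 67000 /M/min)
    second complex → free enzyme + target (k = 210 /min)
    second substrate + free enzyme + target → free enzyme + over-reaction product (k = 6600 /M²/min)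
    second substrate → decomposed reagent (k = 0.00550 /min)
    second substrate + loaded enzyme ⇌ second complex (K = 1.40 /M, k = 38000 /M/min)

With its 19.3% target, midnight gets a ratio of 32.6% from the rule, and the flask holds 24.8%. With 12.9% target, spring gets 14.6%, and the flask holds 5.76%. In autumn second substrate has a half-life of 0.088 d by decomposition alone, against 2300 d by the over-reaction step at 0.0773 d, far longer. Autumn ends with 0.935% target and 0% over-reaction product.

(The numbers in the tables are calculated with constants of no real substance, and the scatter is random.)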